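**Retrosynthetic overview**
- The target comes from its 7‑O‑MOM ether by mild acid cleavage; the C3 stereocentre is already in place.
- Ring C is the only ring formed. Its C3–C4 bond is made by an enantioselective intramolecular acyl‑anion (Breslow intermediate) 1,6‑addition to a para‑quinone methide, released in situ by fluoride from a silyl ether/benzylic acetate.
- Both prenyl groups are introduced together by a twofold Stille coupling on the open‑chain dibromide.
- The C2–O1 ether bond comes from opening a racemic ring B styrene oxide with a ring A salicylaldehyde phenol, acetylated in the same pot.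
- Rings A and B are bought as 5‑bromo‑2,4‑dihydroxybenzaldehyde and 3‑bromo‑4‑hydroxybenzaldehyde.

Assumption: the SMILES is read as the (3S) enantiomer; the sense of induction of the new ring closure must be confirmed on the first run, and the catalyst enantiomer (both are commercial) is chosen to deliver (3S).

**Step 1**
Reactants: 1 3‑bromo‑4‑hydroxybenzaldehyde
Product: 2 3‑bromo‑4‑[(triisopropylsilyl)oxy]benzaldehyde
Conditions: TIPSCl (1.1 equiv), imidazole (2 equiv), DMF, rt
Reagents that add atoms: chlorotriisopropylsilane, CC(C)[Si](Cl)(C(C)C)C(C)C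
Why: Imidazole‑mediated silylation of the acidic phenol; the bulky silyl ether survives the basic steps 2 and 4 and later serves as the fluoride‑triggered switch for quinone methide formation.

**Step 2**
Reactants: 2 3‑bromo‑4‑[(triisopropylsilyl)oxy]benzaldehyde
Product: 3 2‑{3‑bromo‑4‑[(triisopropylsilyl)oxy]phenyl}oxirane (racemic)
Conditions: Me3S+ I− (1.3 equiv), KN(SiMe3)2 (1.25 equiv), THF, −10 °C → rt
Reagents that add atoms: trimethylsulfonium iodide, C[S+](C)C.[I-]
Why: Corey–Chaykovsky epoxidation (ylide addition to the aldehyde, betaine closure); the new stereocentre is left racemic on purpose because it is erased at the quinone methide stage.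

**Step 3**
Reactants: 4 5‑bromo‑2,4‑dihydroxybenzaldehyde
Product: 5 5‑bromo‑2‑hydroxy‑4‑(methoxymethoxy)benzaldehyde
Conditions: MOMCl (1.05 equiv), i‑Pr2NEt (1.2 equiv), CH2Cl2, 0 °C → rt
Reagents that add atoms: chloromethyl methyl ether, COCCl
Why: Chemoselective O‑alkylation: the 4‑OH is the more acidic, free phenol while the 2‑OH is hydrogen‑bonded to the aldehyde, so one equivalent of MOMCl gives the 4‑O‑MOM ether.

**Step 4**
Reactants: 5 5‑bromo‑2‑hydroxy‑4‑(methoxymethoxy)benzaldehyde; 3 2‑{3‑bromo‑4‑[(triisopropylsilyl)oxy]phenyl}oxirane (1.2 equiv)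
Product: 7 1‑{3‑bromo‑4‑[(triisopropylsilyl)oxy]phenyl}‑2‑[4‑bromo‑2‑formyl‑5‑(methoxymethoxy)phenoxy]ethyl acetate (racemic), via hydroxy ether 6 (not isolated)
Conditions: K2CO3 (0.3 equiv), DMF, 80 °C; then Ac2O, Et3N, 4‑(dimethylamino)pyridine (10 mol %), rt
Reagents that add atoms: acetic anhydride, CC(=O)OC(C)=O
Why: Base‑catalysed SN2 opening of the epoxide by the phenoxide at the unhindered CH2 terminus (the meta‑bromine disfavours benzylic ionisation), then acetylation of the secondary benzylic alcohol in the same pot to install the leaving group; the stereocentre is racemic and irrelevant.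

**Step 5**
Reactants: 7 1‑{3‑bromo‑4‑[(triisopropylsilyl)oxy]phenyl}‑2‑[4‑bromo‑2‑formyl‑5‑(methoxymethoxy)phenoxy]ethyl acetate
Product: 8 1‑{3‑(3‑methylbut‑2‑en‑1‑yl)‑4‑[(triisopropylsilyl)oxy]phenyl}‑2‑[2‑formyl‑5‑(methoxymethoxy)‑4‑(3‑methylbut‑2‑en‑1‑yl)phenoxy]ethyl acetate (racemic)
Conditions: tributyl(prenyl)stannane (3 equiv), Pd(PPh3)4 (10 mol %), DMF, 95 °C
Reagents that add atoms: tributyl(3‑methylbut‑2‑en‑1‑yl)stannane, CCCC[Sn](CCCC)(CCCC)CC=C(C)C
Why: Twofold Migita–Kosugi–Stille coupling under neutral conditions: zerovalent palladium inserts into each C–Br bond and reductive elimination at the less hindered allyl terminus gives the linear prenyl arene; aldehyde, acetate, silyl ether and MOM ether are inert.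

**Step 6**
Reactants: 8 1‑{3‑(3‑methylbut‑2‑en‑1‑yl)‑4‑[(triisopropylsilyl)oxy]phenyl}‑2‑[2‑formyl‑5‑(methoxymethoxy)‑4‑(3‑methylbut‑2‑en‑1‑yl)phenoxy]ethyl acetate
Product: 10 (3S)‑3‑[4‑hydroxy‑3‑(3‑methylbut‑2‑en‑1‑yl)phenyl]‑7‑(methoxymethoxy)‑6‑(3‑methylbut‑2‑en‑1‑yl)‑2,3‑dihydro‑4H‑chromen‑4‑one, via para‑quinone methide 9 (not isolated)
Conditions: cis‑2‑(pentafluorophenyl)‑5a,10b‑dihydro‑4H,6H‑indeno[2,1‑b][1,2,4]triazolo[4,3‑d][1,4]oxazin‑2‑ium tetrafluoroborate (20 mol %, the antipode that furnishes 10), CsOAc (20 mol %), CsF (2.5 equiv), 18‑crown‑6 (2.5 equiv), 4 Å MS, THF (0.01 M), −20 → 0 °C; AcOH quench at −20 °C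
Reagents that add atoms: none
Why: Proposed new method: fluoride removes the silyl group and the phenoxide expels acetate to give para‑quinone methide 9, while the triazolylidene adds to the aldehyde to give a Breslow intermediate (acyl anion equivalent) whose nucleophilic carbon closes ring C by 6‑exo 1,6‑addition to the electrophilic methide carbon, driven by rearomatisation, with the chiral carbene choosing one face of the planar methide so that racemic 8 converges on (S)‑C3; the closest known reaction types are carbene‑catalysed intermolecular 1,6‑addition of aldehydes to para‑quinone methides, the asymmetric intramolecular Stetter reaction giving 3‑substituted chroman‑4‑ones, carbene‑catalysed ring closure of 2‑(2‑sulfonyloxyethoxy)benzaldehydes to chroman‑4‑ones, and fluoride‑triggered quinone methide generation under carbene catalysis.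

**Step 7**
Reactants: 10 (3S)‑3‑[4‑hydroxy‑3‑(3‑methylbut‑2‑en‑1‑yl)phenyl]‑7‑(methoxymethoxy)‑6‑(3‑methylbut‑2‑en‑1‑yl)‑2,3‑dihydro‑4H‑chromen‑4‑one
Product: 11 (3S)‑7‑hydroxy‑3‑[4‑hydroxy‑3‑(3‑methylbut‑2‑en‑1‑yl)phenyl]‑6‑(3‑methylbut‑2‑en‑1‑yl)‑2,3‑dihydro‑4H‑chromen‑4‑one
Conditions: 3 M aq. HCl, MeOH/THF, 40 °C
Reagents that add atoms: none
Why: Acid‑catalysed solvolysis of the MOM acetal; acid is chosen because the C3 stereocentre of an isoflavanone epimerises through its enolate under base but holds under brief mild acid, and the prenyl alkenes tolerate dilute HCl in methanol.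

**Compound list**
1 | 3‑bromo‑4‑hydroxybenzaldehyde | O=Cc1ccc(O)c(Br)c1 | starting material
2 | 3‑bromo‑4‑[(triisopropylsilyl)oxy]benzaldehyde | CC(C)[Si](Oc1ccc(C=O)cc1Br)(C(C)C)C(C)C | intermediate
3 | 2‑{3‑bromo‑4‑[(triisopropylsilyl)oxy]phenyl}oxirane (racemic) | CC(C)[Si](Oc1ccc(C2CO2)cc1Br)(C(C)C)C(C)C | intermediate
4 | 5‑bromo‑2,4‑dihydroxybenzaldehyde | O=Cc1cc(Br)c(O)cc1O | starting material
5 | 5‑bromo‑2‑hydroxy‑4‑(methoxymethoxy)benzaldehyde | COCOc1cc(O)c(C=O)cc1Br | intermediate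
6 | 5‑bromo‑2‑(2‑{3‑bromo‑4‑[(triisopropylsilyl)oxy]phenyl}‑2‑hydroxyethoxy)‑4‑(methoxymethoxy)benzaldehyde (racemic, not isolated) | COCOc1cc(OCC(O)c2ccc(O[Si](C(C)C)(C(C)C)C(C)C)c(Br)c2)c(C=O)cc1Br | intermediate
7 | 1‑{3‑bromo‑4‑[(triisopropylsilyl)oxy]phenyl}‑2‑[4‑bromo‑2‑formyl‑5‑(methoxymethoxy)phenoxy]ethyl acetate (racemic) | COCOc1cc(OCC(OC(C)=O)c2ccc(O[Si](C(C)C)(C(C)C)C(C)C)c(Br)c2)c(C=O)cc1Br | intermediate
8 | 1‑{3‑(3‑methylbut‑2‑en‑1‑yl)‑4‑[(triisopropylsilyl)oxy]phenyl}‑2‑[2‑formyl‑5‑(methoxymethoxy)‑4‑(3‑methylbut‑2‑en‑1‑yl)phenoxy]ethyl acetate (racemic) | COCOc1cc(OCC(OC(C)=O)c2ccc(O[Si](C(C)C)(C(C)C)C(C)C)c(CC=C(C)C)c2)c(C=O)cc1CC=C(C)C | intermediate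
9 | 2‑{2‑[3‑(3‑methylbut‑2‑en‑1‑yl)‑4‑oxocyclohexa‑2,5‑dien‑1‑ylidene]ethoxy}‑4‑(methoxymethoxy)‑5‑(3‑methylbut‑2‑en‑1‑yl)benzaldehyde (not isolated) | COCOc1cc(OCC=C2C=CC(=O)C(CC=C(C)C)=C2)c(C=O)cc1CC=C(C)C | intermediate
10 | (3S)‑3‑[4‑hydroxy‑3‑(3‑methylbut‑2‑en‑1‑yl)phenyl]‑7‑(methoxymethoxy)‑6‑(3‑methylbut‑2‑en‑1‑yl)‑2,3‑dihydro‑4H‑chromen‑4‑one | CC(C)=CCc1cc([C@H]2COc3cc(OCOC)c(CC=C(C)C)cc3C2=O)ccc1O | intermediate
11 | (3S)‑7‑hydroxy‑3‑[4‑hydroxy‑3‑(3‑methylbut‑2‑en‑1‑yl)phenyl]‑6‑(3‑methylbut‑2‑en‑1‑yl)‑2,3‑dihydro‑4H‑chromen‑4‑one | CC(C)=CCc1cc([C@H]2COc3cc(O)c(CC=C(C)C)cc3C2=O)ccc1O | target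

**Step count**
Total: 7 steps. Longest linear sequence: 6 steps (1 → 2 → 3 → 7 → 8 → 10 → 11, steps 1, 2, 4, 5, 6, 7).

**Steps most likely to fail, with fallbacks**

Step 6 (the ring closure). The free quinone methide may oligomerise or tautomerise to the vinylphenol faster than it is trapped, the enantioselectivity is untested, and the product can epimerise if the basic mixture warms. The fallback sets the stereocentre by enantioselective protonation instead of in the C–C bond formation. It sets out from 8: cyclisation with the achiral carbene from 2‑mesityl‑6,7‑dihydro‑5H‑pyrrolo[2,1‑c][1,2,4]triazol‑2‑ium chloride under the same fluoride trigger (slow fluoride dosing, rt) gives the racemic MOM‑protected isoflavanone F1. TMSOTf/Et3N in CH2Cl2 at 0 °C converts this into the bis‑silylated enol ether 4‑(trimethylsilyloxy)‑2H‑chromene F2. Protonation of the silyl enol ether with phenol (1.1 equiv) under a chiral Brønsted acid catalyst, the N‑triflyl thiophosphoramide of 3,3'‑bis(2,4,6‑triisopropylphenyl)‑1,1'‑bi‑2‑naphthol (5 mol %, toluene, −78 °C), followed by an aqueous citric acid work‑up that frees the aryl O–SiMe3, returns to the route at 10.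

Step 5 (twofold prenyl Stille). Oxidative addition next to the bulky silyl ether may be slow, some branched 1,1‑dimethylallyl isomer may form, and the aldehyde or benzylic acetate may not tolerate prolonged heating with palladium and stannane. The fallback sets out from 7 and replaces direct prenylation by allylation and olefin metathesis. A twofold Stille coupling with allyltributylstannane (Pd(PPh3)4, toluene, 100 °C; no regiochemical ambiguity) gives the bis‑allyl acetate F5. Cross‑metathesis with 2‑methyl‑2‑butene as co‑solvent (second‑generation Grubbs catalyst RuCl2(H2IMes)(PCy3)(=CHPh), 5 mol %, CH2Cl2, 40 °C) converts both allyl groups into prenyl groups and returns to the route at 8.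

Step 4 (epoxide opening). The hydrogen‑bonded, electron‑poor phenoxide is a weak nucleophile, some attack at the benzylic carbon is possible, and the aryl silyl ether may migrate at 80 °C. The fallback fixes the regiochemistry before the ether bond is made and sets out from 2. Wittig methylenation (Ph3P+CH3 Br−, KOt‑Bu, THF, 0 °C) gives the styrene [2‑bromo‑4‑ethenylphenoxy]triisopropylsilane F3. Markovnikov bromo‑acetoxylation (N‑bromosuccinimide, AcOH, rt) gives 2‑bromo‑1‑{3‑bromo‑4‑[(triisopropylsilyl)oxy]phenyl}ethyl acetate F4. Phenol 5 is then O‑alkylated with this primary bromide (K2CO3, NaI cat., acetone, 50 °C), as phenols are with 2‑bromoethyl acetate, and the route is rejoined at 7.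

**Further compounds**
F1 | step 6 | 3‑[4‑hydroxy‑3‑(3‑methylbut‑2‑en‑1‑yl)phenyl]‑7‑(methoxymethoxy)‑6‑(3‑methylbut‑2‑en‑1‑yl)‑2,3‑dihydro‑4H‑chromen‑4‑one (racemic) | CC(C)=CCc1cc(C2COc3cc(OCOC)c(CC=C(C)C)cc3C2=O)ccc1O
F2 | step 6 | {[7‑(methoxymethoxy)‑6‑(3‑methylbut‑2‑en‑1‑yl)‑3‑{3‑(3‑methylbut‑2‑en‑1‑yl)‑4‑[(trimethylsilyl)oxy]phenyl}‑2H‑chromen‑4‑yl]oxy}trimethylsilane | COCOc1cc2OCC(c3ccc(O[Si](C)(C)C)c(CC=C(C)C)c3)=C(O[Si](C)(C)C)c2cc1CC=C(C)C
F3 | step 4 | [2‑bromo‑4‑ethenylphenoxy]triisopropylsilane | C=Cc1ccc(O[Si](C(C)C)(C(C)C)C(C)C)c(Br)c1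
F4 | step 4 | 2‑bromo‑1‑{3‑bromo‑4‑[(triisopropylsilyl)oxy]phenyl}ethyl acetate (racemic) | CC(=O)OC(CBr)c1ccc(O[Si](C(C)C)(C(C)C)C(C)C)c(Br)c1
F5 | step 5 | 1‑{3‑(prop‑2‑en‑1‑yl)‑4‑[(triisopropylsilyl)oxy]phenyl}‑2‑[2‑formyl‑5‑(methoxymethoxy)‑4‑(prop‑2‑en‑1‑yl)phenoxy]ethyl acetate (racemic) | COCOc1cc(OCC(OC(C)=O)c2ccc(O[Si](C(C)C)(C(C)C)C(C)C)c(CC=C)c2)c(C=O)cc1CC=C
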